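## Retrosynthet­ic overview

- Numbering: lactone O1, C2 (C=O), C3, C4, C5; C6 is the exocyclic methine carrying ring A (3-hydroxy-4,5-dimethoxyphenyl); C7 is the methylene on C4 carrying ring B (4-hydroxy-3-methoxyphenyl). The target is (3E,4R).
- Feature the plan rests on: C3 and C4 are the α- and β-carbons of an unsubstituted butenolide, so the enolate made by adding the ring B benzyl unit to C4 can take up the ring A carbon at C3.
- The E C3=C6 alkene is cut back to a C6 carbinol (sulfonate, E1cB elimination; MOM removal last). C4–C7 and C3–C6 are then cut together: copper/phosphoramidite-catalysed conjugate benzylation of furan-2(5H)-one with aldol trapping by the ring A aldehyde.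
- The benzylzinc chloride comes from vanillin (MOM ether, reduction, chloride, zinc insertion); the aldehyde is MOM-protected 3-hydroxy-4,5-dimethoxybenzaldehyde.
- Ring order: no ring is built; the lactone is bought as furan-2(5H)-one and both arenes arrive with the aldehydes.

Key step: step 6

Assumption: the sense of induction of a given phosphoramidite antipode with a benzylic zinc nucleophile on furan-2(5H)-one cannot be predicted with confidence; the (S,R,R) ligand is written, and its (R,S,S) antipode is used instead if a test run shows the 4S series.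

## Route

Step 1
Reactants: 1 vanillin (4-hydroxy-3-methoxybenzaldehyde)
Product: 2 3-methoxy-4-(methoxymethoxy)benzaldehyde
Conditions: MOMCl, iPr2NEt, CH2Cl2, 0 °C → rt
Reagents that add atoms: chloromethyl methyl ether (MOMCl), COCCl
Why: O-alkylation of the phenol with the α-chloro ether under amine base (MOM acetal protection) is routine for vanillin-type phenols and leaves the aldehyde untouched.

Step 2
Reactants: 2 3-methoxy-4-(methoxymethoxy)benzaldehyde
Product: 3 [3-methoxy-4-(methoxymethoxy)phenyl]methanol
Conditions: NaBH4, MeOH, 0 °C
Reagents that add atoms: none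
Why: Borohydride reduction of an aromatic aldehyde to the benzylic alcohol is reliable, and the basic medium does not touch the MOM acetal.

Step 3
Reactants: 3 [3-methoxy-4-(methoxymethoxy)phenyl]methanol
Product: 5 4-(chloromethyl)-2-methoxy-1-(methoxymethoxy)benzene, via benzylic mesylate 4 (not isolated)
Conditions: MsCl, Et3N, LiCl, THF, 0 °C → rt; crude chloride used after filtration through basic alumina
Reagents that add atoms: lithium chloride, [Li+].[Cl-]
Why: Sulfonylation followed by chloride displacement of the electron-rich benzylic mesylate (Collington–Meyers-type chlorination) runs under amine-buffered conditions, so no free acid reaches the MOM acetal.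

Step 4
Reactants: 5 4-(chloromethyl)-2-methoxy-1-(methoxymethoxy)benzene
Product: 6 [3-methoxy-4-(methoxymethoxy)benzyl]zinc chloride (LiCl complex, THF solution, titrated with iodine)
Conditions: Zn dust (activated with BrCH2CH2Br and Me3SiCl), LiCl, THF, 25 °C
Reagents that add atoms: zinc, [Zn]
Why: Direct oxidative insertion of LiCl-activated zinc into a benzylic C–Cl bond is an established route to benzylic zinc chlorides, tolerates aryl ethers and the MOM acetal, and the LiCl keeps the product off the metal surface so that homocoupling is limited.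

Step 5
Reactants: 7 3-hydroxy-4,5-dimethoxybenzaldehyde
Product: 8 3,4-dimethoxy-5-(methoxymethoxy)benzaldehyde
Conditions: MOMCl, iPr2NEt, CH2Cl2, 0 °C → rt
Reagents that add atoms: chloromethyl methyl ether (MOMCl), COCCl
Why: The same phenol O-alkylation as in step 1 (MOM acetal protection) masks the only acidic proton of the aldehyde component, which would otherwise quench the zinc reagent and the enolate.

Step 6
Reactants: 9 furan-2(5H)-one; 6 [3-methoxy-4-(methoxymethoxy)benzyl]zinc chloride; 8 3,4-dimethoxy-5-(methoxymethoxy)benzaldehyde
Product: 12 (3S,4R)-3-{hydroxy[3,4-dimethoxy-5-(methoxymethoxy)phenyl]methyl}-4-[3-methoxy-4-(methoxymethoxy)benzyl]dihydrofuran-2(3H)-one as a mixture of the two carbinol epimers, via chlorozinc enolate 10 (not isolated), via chlorozinc aldolate 11 (not isolated)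
Conditions: Cu(OTf)2 (5 mol %), (S,R,R)-binaphthol-derived N,N-bis(1-phenylethyl)phosphoramidite (10 mol %), toluene, −40 °C; 9 (1.0 equiv) and 8 (1.2 equiv) present from the start, 6 (1.5 equiv, THF solution) added over 3 h; then sat. aq. NH4Cl
Reagents that add atoms: none
Why: Proposed new method: the zinc reagent reduces Cu(OTf)2 to monovalent copper and transfers its benzyl group to give a phosphoramidite-bound benzylcopper species, which binds the C3=C4 bond of 9 as a π-complex, adds at C4 to a trivalent copper intermediate and reductively eliminates to form C4–C7, releasing chlorozinc enolate 10 and monovalent copper. The closest known reaction type is the copper/phosphoramidite-catalysed enantioselective conjugate addition of dialkylzinc reagents to unsaturated lactones with in situ aldehyde trapping; what is new is a benzylic zinc halide as the nucleophile. No ring is closed. C4 is set by catalyst control, the ligand shielding one face of the copper-bound butenolide, and C3 by substrate control, the aldehyde approaching enolate 10 anti to the new C4 benzyl group to give the trans lactone; the C6 carbinol centre is left uncontrolled because step 7 removes it. The step needs 1,4-addition to outrun direct addition of the benzylzinc reagent to aldehyde 8, which should be secured by the low temperature, by slow addition that keeps free zinc reagent scarce, and by the low electrophilicity of the trialkoxy-substituted aldehyde. Keeping 8 in the flask converts enolate 10 to aldolate 11 before it can fragment to a ketene or add to a second butenolide.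

Step 7
Reactants: 12 trans aldol adduct (both carbinol epimers)
Product: 14 (3E,4R)-3-[3,4-dimethoxy-5-(methoxymethoxy)benzylidene]-4-[3-methoxy-4-(methoxymethoxy)benzyl]dihydrofuran-2(3H)-one, via carbinol mesylate 13 (not isolated)
Conditions: MsCl, Et3N, CH2Cl2, 0 °C; then DBU, 0 °C → rt
Reagents that add atoms: none
Why: Mesylation and E1cB elimination through the lactone enolate should funnel both carbinol epimers to the more stable E-arylidene lactone (aryl anti to the lactone carbonyl), while the C4–H, being γ and only weakly acidic, should stay untouched under brief amidine treatment.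

Step 8
Reactants: 14 bis-MOM (3E,4R)-arylidene lactone
Product: 15 (3E,4R)-3-[(3-hydroxy-4,5-dimethoxyphenyl)methylidene]-4-[(4-hydroxy-3-methoxyphenyl)methyl]oxolan-2-one (target)
Conditions: HCl (1.25 M in MeOH), MeOH/THF, 0 °C → rt
Reagents that add atoms: none
Why: Acid-catalysed acetal exchange with methanol (MOM cleavage) should free both phenols as dimethoxymethane is formed, and dilute acid at room temperature should affect neither the conjugated lactone, the E alkene nor C4.

## Compound list

1 | vanillin (4-hydroxy-3-methoxybenzaldehyde) | COc1cc(C=O)ccc1O | starting material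
2 | 3-methoxy-4-(methoxymethoxy)benzaldehyde | COCOc1ccc(C=O)cc1OC | intermediate
3 | [3-methoxy-4-(methoxymethoxy)phenyl]methanol | COCOc1ccc(CO)cc1OC | intermediate
4 | 3-methoxy-4-(methoxymethoxy)benzyl methanesulfonate (not isolated) | COCOc1ccc(COS(C)(=O)=O)cc1OC | intermediate
5 | 4-(chloromethyl)-2-methoxy-1-(methoxymethoxy)benzene | COCOc1ccc(CCl)cc1OC | intermediate
6 | [3-methoxy-4-(methoxymethoxy)benzyl]zinc chloride (LiCl complex in THF) | COCOc1ccc(C[Zn]Cl)cc1OC | intermediate
7 | 3-hydroxy-4,5-dimethoxybenzaldehyde | COc1cc(C=O)cc(O)c1OC | starting material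
8 | 3,4-dimethoxy-5-(methoxymethoxy)benzaldehyde | COCOc1cc(C=O)cc(OC)c1OC | intermediate
9 | furan-2(5H)-one | O=C1OCC=C1 | starting material
10 | chlorozinc enolate of (R)-4-[3-methoxy-4-(methoxymethoxy)benzyl]dihydrofuran-2(3H)-one (not isolated) | COCOc1ccc(C[C@H]2COC(O[Zn]Cl)=C2)cc1OC | intermediate
11 | chlorozinc aldolate of 12, (3S,4R), both carbinol epimers (not isolated) | COCOc1ccc(C[C@H]2COC(=O)[C@@H]2C(O[Zn]Cl)c2cc(OCOC)c(OC)c(OC)c2)cc1OC | intermediate
12 | (3S,4R)-3-{hydroxy[3,4-dimethoxy-5-(methoxymethoxy)phenyl]methyl}-4-[3-methoxy-4-(methoxymethoxy)benzyl]dihydrofuran-2(3H)-one, both carbinol epimers | COCOc1ccc(C[C@H]2COC(=O)[C@@H]2C(O)c2cc(OCOC)c(OC)c(OC)c2)cc1OC | intermediate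
13 | methanesulfonate of carbinol 12, (3S,4R), both epimers (not isolated) | COCOc1ccc(C[C@H]2COC(=O)[C@@H]2C(OS(C)(=O)=O)c2cc(OCOC)c(OC)c(OC)c2)cc1OC | intermediate
14 | (3E,4R)-3-[3,4-dimethoxy-5-(methoxymethoxy)benzylidene]-4-[3-methoxy-4-(methoxymethoxy)benzyl]dihydrofuran-2(3H)-one | COCOc1ccc(C[C@H]2COC(=O)/C2=C/c2cc(OCOC)c(OC)c(OC)c2)cc1OC | intermediate
15 | (3E,4R)-3-[(3-hydroxy-4,5-dimethoxyphenyl)methylidene]-4-[(4-hydroxy-3-methoxyphenyl)methyl]oxolan-2-one | COc1cc(C[C@H]2COC(=O)/C2=C/c2cc(O)c(OC)c(OC)c2)ccc1O | target

## Step count and risks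

Total steps: 8. Longest linear sequence: 7 steps (steps 1, 2, 3, 4, 6, 7, 8); step 5 is a one-step side branch.

**Step 6 (key step).** The benzylic zinc chloride may turn over poorly in the copper cycle, may add directly to the aldehyde, or the ligand may give poor facial selectivity at C4 on the small, flat butenolide. The fallback uses auxiliary-controlled alkylation and a lactone enolate aldol, both known chemistry; it sets out from chloride 5 (with aldehyde 8) and comes back at aldol adduct 12.
- (R)-4-Benzyloxazolidin-2-one is N-acylated (n-BuLi, pent-4-enoyl chloride, THF, −78 °C) to (R)-4-benzyl-3-(pent-4-enoyl)oxazolidin-2-one F1.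
- Chloride 5 is exchanged with NaI in acetone to 4-(iodomethyl)-2-methoxy-1-(methoxymethoxy)benzene F2.
- The sodium enolate of F1 (NaN(SiMe3)2, THF, −78 °C) is alkylated by F2 on the face away from the auxiliary benzyl group, which should give (R)-4-benzyl-3-{(S)-2-[3-methoxy-4-(methoxymethoxy)benzyl]pent-4-enoyl}oxazolidin-2-one F3.
- LiBH4 (THF, one equivalent of MeOH, 0 °C) removes the auxiliary to give (S)-2-[3-methoxy-4-(methoxymethoxy)benzyl]pent-4-en-1-ol F4.
- Lemieux–Johnson cleavage of the vinyl group (OsO4 cat., NaIO4, 2,6-lutidine, dioxane/water) gives the hydroxy aldehyde as its lactol, (4R)-4-[3-methoxy-4-(methoxymethoxy)benzyl]tetrahydrofuran-2-ol F5.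
- TEMPO/PhI(OAc)2 in CH2Cl2 oxidises F5 to (R)-4-[3-methoxy-4-(methoxymethoxy)benzyl]dihydrofuran-2(3H)-one F6.
- Deprotonation of F6 with LiN(iPr)2 (THF, −78 °C) and addition of aldehyde 8 anti to the C4 benzyl group should give trans adduct 12, and no step uses acid that would cleave the MOM ethers.

**Step 7.** The electron-rich benzylic mesylate may ionise, DBU may move the alkene into the ring with loss of the C4 centre, or some Z isomer may form. The fallback is a base-free dehydration; it sets out from carbinol 12 and comes back at 14.
- 12 is heated with the Burgess reagent (methyl N-(triethylammoniosulfonyl)carbamate) in toluene at 50 °C.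
- The resulting triethylammonium sulfamate ester of 12 F7 should lose the sulfamate by intramolecular syn elimination without any free base.
- Any (3Z,4R) geometric isomer of 14 F8 formed from the other carbinol epimer is equilibrated to the E isomer 14 with catalytic I2 in CH2Cl2 under daylight.

**Step 4.** Wurtz-type homocoupling of the electron-rich benzylic chloride at the zinc surface, or sluggish insertion, may consume the chloride. The fallback makes the carbon–zinc bond by transmetalation; it sets out from chloride 5 and comes back at zinc reagent 6.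
- 5 is stirred with Mg turnings, LiCl and ZnCl2 in THF at 25 °C.
- The transient [3-methoxy-4-(methoxymethoxy)benzyl]magnesium chloride F9 is captured at once by ZnCl2, so its stationary concentration stays low.
- MgCl2 is precipitated with 1,4-dioxane and filtered off before titration, because magnesium salts promote direct carbonyl addition in step 6.

## Further compounds

F1 | step 6 | (R)-4-benzyl-3-(pent-4-enoyl)oxazolidin-2-one | C=CCCC(=O)N1[C@H](Cc2ccccc2)COC1=O
F2 | step 6 | 4-(iodomethyl)-2-methoxy-1-(methoxymethoxy)benzene | COCOc1ccc(CI)cc1OC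
F3 | step 6 | (R)-4-benzyl-3-{(S)-2-[3-methoxy-4-(methoxymethoxy)benzyl]pent-4-enoyl}oxazolidin-2-one | C=CC[C@@H](Cc1ccc(OCOC)c(OC)c1)C(=O)N1[C@H](Cc2ccccc2)COC1=O
F4 | step 6 | (S)-2-[3-methoxy-4-(methoxymethoxy)benzyl]pent-4-en-1-ol | C=CC[C@@H](Cc1ccc(OCOC)c(OC)c1)CO
F5 | step 6 | (4R)-4-[3-methoxy-4-(methoxymethoxy)benzyl]tetrahydrofuran-2-ol (both anomers) | OC1C[C@@H](Cc2ccc(OCOC)c(OC)c2)CO1
F6 | step 6 | (R)-4-[3-methoxy-4-(methoxymethoxy)benzyl]dihydrofuran-2(3H)-one | O=C1C[C@@H](Cc2ccc(OCOC)c(OC)c2)CO1
F7 | step 7 | triethylammonium N-(methoxycarbonyl)sulfamate ester of carbinol 12 | COCOc1ccc(C[C@H]2COC(=O)[C@@H]2C(OS(=O)(=O)NC(=O)OC)c2cc(OCOC)c(OC)c(OC)c2)cc1OC.CCN(CC)CC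
F8 | step 7 | (3Z,4R)-3-[3,4-dimethoxy-5-(methoxymethoxy)benzylidene]-4-[3-methoxy-4-(methoxymethoxy)benzyl]dihydrofuran-2(3H)-one | COCOc1ccc(C[C@H]2COC(=O)/C2=C\c2cc(OCOC)c(OC)c(OC)c2)cc1OC
F9 | step 4 | [3-methoxy-4-(methoxymethoxy)benzyl]magnesium chloride | COCOc1ccc(C[Mg]Cl)cc1OC
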